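**Retrosynthetic overview**

1. Peniophorin ⇒ open methyl ester. Ring B (the lactone, O1–C2 bond) closes last, once the C6 oxygen is freed and the enol at C7a can form.
2. Ring A ⇒ 4-allenyl-4-hydroxycyclobutenone, by thermal 4π opening then 6π closure that forms C3a–C7a. The strategy rests on the pattern of ring A (C3a to C7a, benzofuran numbering): C5 and C7a are para oxygen-bearing carbons with C6–O and C7–Ph between them, and C3a carries the exocyclic C3a=C3 bond. An allenyl vinylketene closes to exactly this array.
3. Allenylcyclobutenone ⇒ 3-methoxy-4-phenylcyclobutenedione plus the silyl ketene acetal of methyl 2,4-bis(4-methoxyphenyl)but-3-ynoate, joined through the γ-carbon (alkynylogous Mukaiyama aldol). A lithium enolate of this ester is expected to react at its α-carbon, so the silyl acetal is used instead.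
4. Dione ⇒ dimethyl squarate + PhLi. Alkynoate ⇒ aryldiazoacetate + 4-ethynylanisole (copper-catalysed coupling).
5. Ring order: cyclobutene (supplied by the squarate), ring A (step 6), ring B (step 7).

Key step: step 6

Assumption: the target is achiral, so no stereocentre has to be set; the carbinol centre and allene axis of 11 are carried as the racemic diastereomer mixture because step 6 destroys both.

**Step 1**
Reactants: 1 dimethyl squarate; 2 phenyllithium
Product: 5 3-methoxy-4-phenylcyclobut-3-ene-1,2-dione, via lithium alkoxide 3 (not isolated), via trifluoroacetate 4 (not isolated)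
Conditions: PhLi, THF, −78 °C; (CF3CO)2O, −78 °C; aq. NH4Cl, rt
Reagents that add atoms: water, SMILES O
Why: 1,2-addition of the organolithium to one of the two equivalent carbonyls of 1 gives alkoxide 3, and trifluoroacetylation to 4, ionization and hydrolytic loss of methanol on work-up transpose the carbonyl, the standard squarate addition/acid rearrangement route to 3-alkoxy-4-arylcyclobutenediones.

**Step 2**
Reactants: 6 methyl 4-methoxyphenylacetate
Product: 7 methyl 2-diazo-2-(4-methoxyphenyl)acetate
Conditions: 4-AcNHC6H4SO2N3, DBU, MeCN, 0 °C to rt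
Reagents that add atoms: 4-acetamidobenzenesulfonyl azide, SMILES CC(=O)Nc1ccc(cc1)S(=O)(=O)N=[N+]=[N-]
Why: Regitz diazo transfer, in which the DBU-generated ester enolate attacks the sulfonyl azide and the adduct collapses to the aryldiazoacetate and the sulfonamide.

**Step 3**
Reactants: 7 methyl 2-diazo-2-(4-methoxyphenyl)acetate; 8 4-ethynylanisole
Product: 9 methyl 2,4-bis(4-methoxyphenyl)but-3-ynoate (racemic)
Conditions: CuI (10 mol %), MeCN, rt, slow addition of 7
Reagents that add atoms: none
Why: Copper-catalysed carbene/terminal alkyne cross-coupling, in which the copper acetylide of 8 takes up the carbene from 7, the alkynyl group migrates to the carbene carbon and protonation releases the 3-alkynoate with loss of N2.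

**Step 4**
Reactants: 9 methyl 2,4-bis(4-methoxyphenyl)but-3-ynoate
Product: 10 tert-butyl{[1-methoxy-2,4-bis(4-methoxyphenyl)but-1-en-3-yn-1-yl]oxy}dimethylsilane (E/Z mixture)
Conditions: LiN(SiMe3)2, THF, −78 °C; t-BuMe2SiCl, DMPU, −78 °C to rt
Reagents that add atoms: tert-butyldimethylsilyl chloride, SMILES CC(C)(C)[Si](C)(C)Cl
Why: Ketene silyl acetal formation, in which deprotonation of the doubly activated C2–H of 9 (or of any allenoate tautomer carried with it) gives one delocalized lithium enolate that the hard silyl chloride traps on oxygen; the acetal geometry is irrelevant.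

**Step 5**
Reactants: 10 tert-butyl{[1-methoxy-2,4-bis(4-methoxyphenyl)but-1-en-3-yn-1-yl]oxy}dimethylsilane; 5 3-methoxy-4-phenylcyclobut-3-ene-1,2-dione
Product: 11 methyl 4-(1-hydroxy-2-methoxy-4-oxo-3-phenylcyclobut-2-en-1-yl)-2,4-bis(4-methoxyphenyl)buta-2,3-dienoate (racemic, mixture of diastereomers)
Conditions: BF3·OEt2, CH2Cl2, −78 °C; aq. NaHCO3
Reagents that add atoms: none
Why: Alkynylogous Mukaiyama aldol through an open transition state, in which BF3 activates the C2 carbonyl of 5 (the ketone next to C–OMe, more electrophilic than the vinylogous-ester carbonyl C1) and 10, its α-carbon blocked by the aryl group and the silyl acetal, attacks through the alkyne terminus to give the tetrasubstituted allenoate; the carbinol centre and allene axis form without control, which is harmless.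

**Step 6**
Reactants: 11 methyl 4-(1-hydroxy-2-methoxy-4-oxo-3-phenylcyclobut-2-en-1-yl)-2,4-bis(4-methoxyphenyl)buta-2,3-dienoate
Product: 13 methyl (Z)-2-[5-hydroxy-4-methoxy-6-(4-methoxyphenyl)-2-oxo-3-phenylcyclohexa-3,5-dien-1-ylidene]-2-(4-methoxyphenyl)acetate, via allenyl vinylketene 12 (not isolated)
Conditions: toluene (0.01 M, degassed), 110 °C
Reagents that add atoms: none
Why: Heating cleaves the C1–C4 bond of the cyclobutenone in a conrotatory 4π electrocyclic opening, the donor hydroxyl turning outward so that the allenyl group lies cis to the ketene in 12. The ketene carbon (future C7a) then bonds to the central allene carbon (future C3a) in a thermal disrotatory 6π electrocyclization that closes ring A as a six-membered cyclohexadienone and leaves the distal allene bond as exocyclic C3a=C3; this is the Moore-type ring expansion known for 4-allenylcyclobutenones giving o-quinone methides. No stereocentre is formed, and the carbinol centre and allene axis of 11 both vanish, so the diastereomers converge. The step needs outward rotation of the hydroxyl, secured by the torquoselectivity of donor substituents, and closure at the proximal allene bond, the only one that gives a six-membered ring. The C3a=C3 geometry depends on which allene face meets the ketene, with the smaller ester expected to turn toward the C7a carbonyl (Z); any E isomer or benzoquinone tautomer should still reach the same lactone in step 7 through acid-mediated equilibration.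

**Step 7**
Reactants: 13 methyl (Z)-2-[5-hydroxy-4-methoxy-6-(4-methoxyphenyl)-2-oxo-3-phenylcyclohexa-3,5-dien-1-ylidene]-2-(4-methoxyphenyl)acetate
Product: 15 peniophorin, via demethylated ester 14 (not isolated)
Conditions: BBr3 (excess), CH2Cl2, −78 °C to rt; H2O; aq. HCl, THF, 50 °C
Reagents that add atoms: none
Why: Lewis-acid ether cleavage by BBr3 removes the two aryl methyl groups and the vinylogous-ester methyl at C6, and after hydrolysis 14 tautomerizes to its C7a enol, which acylates on the Z-disposed ester (acid-catalysed 5-exo-trig lactonization) to close ring B with loss of methanol.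

**Compound list**

1 | dimethyl squarate | COC1=C(OC)C(=O)C1=O | starting material
2 | phenyllithium | [Li]c1ccccc1 | starting material
3 | lithium 2,3-dimethoxy-4-oxo-1-phenylcyclobut-2-en-1-olate (racemic) | [Li+].[O-]C1(c2ccccc2)C(OC)=C(OC)C1=O | intermediate
4 | 2,3-dimethoxy-4-oxo-1-phenylcyclobut-2-en-1-yl trifluoroacetate (racemic) | O=C(OC1(c2ccccc2)C(OC)=C(OC)C1=O)C(F)(F)F | intermediate
5 | 3-methoxy-4-phenylcyclobut-3-ene-1,2-dione | COC1=C(c2ccccc2)C(=O)C1=O | intermediate
6 | methyl 4-methoxyphenylacetate | COC(=O)Cc1ccc(OC)cc1 | starting material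
7 | methyl 2-diazo-2-(4-methoxyphenyl)acetate | COC(=O)C(=[N+]=[N-])c1ccc(OC)cc1 | intermediate
8 | 4-ethynylanisole | COc1ccc(cc1)C#C | starting material
9 | methyl 2,4-bis(4-methoxyphenyl)but-3-ynoate (racemic) | COC(=O)C(C#Cc1ccc(OC)cc1)c1ccc(OC)cc1 | intermediate
10 | tert-butyl{[1-methoxy-2,4-bis(4-methoxyphenyl)but-1-en-3-yn-1-yl]oxy}dimethylsilane (E/Z mixture) | COC(O[Si](C)(C)C(C)(C)C)=C(C#Cc1ccc(OC)cc1)c1ccc(OC)cc1 | intermediate
11 | methyl 4-(1-hydroxy-2-methoxy-4-oxo-3-phenylcyclobut-2-en-1-yl)-2,4-bis(4-methoxyphenyl)buta-2,3-dienoate (racemic, diastereomer mixture) | COC(=O)C(c1ccc(OC)cc1)=C=C(c1ccc(OC)cc1)C1(O)C(OC)=C(c2ccccc2)C1=O | intermediate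
12 | methyl (5Z)-5-hydroxy-6-methoxy-2,4-bis(4-methoxyphenyl)-8-oxo-7-phenylocta-2,3,5,7-tetraenoate (racemic allene) | COC(=O)C(c1ccc(OC)cc1)=C=C(c1ccc(OC)cc1)/C(O)=C(OC)\C(c1ccccc1)=C=O | intermediate
13 | methyl (Z)-2-[5-hydroxy-4-methoxy-6-(4-methoxyphenyl)-2-oxo-3-phenylcyclohexa-3,5-dien-1-ylidene]-2-(4-methoxyphenyl)acetate | COC(=O)/C(c1ccc(OC)cc1)=C1\C(=O)C(c2ccccc2)=C(OC)C(O)=C1c1ccc(OC)cc1 | intermediate
14 | methyl (Z)-2-[4,5-dihydroxy-6-(4-hydroxyphenyl)-2-oxo-3-phenylcyclohexa-3,5-dien-1-ylidene]-2-(4-hydroxyphenyl)acetate | COC(=O)/C(c1ccc(O)cc1)=C1\C(=O)C(c2ccccc2)=C(O)C(O)=C1c1ccc(O)cc1 | intermediate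
15 | peniophorin, 5-hydroxy-3,4-bis(4-hydroxyphenyl)-7-phenyl-1-benzofuran-2,6-dione | O=C1OC2=C(c3ccccc3)C(=O)C(O)=C(c3ccc(O)cc3)C2=C1c1ccc(O)cc1 | target

**Step count**

Total steps: 7. Longest linear sequence: 6 steps (6 → 7 → 9 → 10 → 11 → 13 → 15); step 1 is a one-step side branch.

**Steps most likely to fail**

1. Step 6. The hydroxyl may rotate inward so that it captures the ketene, the hindered carbinol may fragment by retro-aldol cleavage before the ring opens, or the quinone methide may decompose at 110 °C. The fallback builds ring A by the parent alkenyl ring expansion and adds the C3 unit afterwards; it sets out from 5 and comes back at 15.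
   - Addition of 1-(4-methoxyphenyl)ethenyllithium (THF, −78 °C) to the C2 carbonyl of 5 should give 4-hydroxy-3-methoxy-4-[1-(4-methoxyphenyl)ethenyl]-2-phenylcyclobut-2-en-1-one F1.
   - Heating F1 in toluene at 110 °C should give, by ring opening, 6π closure and tautomerization, 3-methoxy-5-(4-methoxyphenyl)-2-phenylbenzene-1,4-diol F2.
   - Ag2O should oxidize F2 to 2-methoxy-6-(4-methoxyphenyl)-3-phenylcyclohexa-2,5-diene-1,4-dione F3, whose only unsubstituted carbon is the future C3a.
   - Mukaiyama–Michael addition of {[1-methoxy-2-(4-methoxyphenyl)ethenyl]oxy}trimethylsilane F4 (from 6, LiN(i-Pr)2, Me3SiCl) to F3 (TiCl4, CH2Cl2, −78 °C), then acidic work-up, should form C3a–C3 and lactonize to 5-hydroxy-6-methoxy-3,4-bis(4-methoxyphenyl)-7-phenyl-1-benzofuran-2(3H)-one F5.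
   - BBr3 should then give 5,6-dihydroxy-3,4-bis(4-hydroxyphenyl)-7-phenyl-1-benzofuran-2(3H)-one F6, which air or Ag2O should dehydrogenate to 15.

2. Step 5. Bond formation may occur through the α-carbon of the acetal (giving a propargylic quaternary adduct), or the nucleophile may attack C3 of the dione with displacement of methoxide. The fallback drops the silyl acetal and the Lewis acid; it sets out from 9 and 5 and comes back at 11. A base-catalysed direct alkynylogous aldol is run under equilibrium control (catalytic LiN(SiMe3)2, THF, −40 °C, quench with AcOH). A congested α-aldolate can revert, whereas the conjugated γ-adduct should accumulate. It makes no new compound (F0).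

3. Step 7. Ether cleavage may be incomplete, HBr may add to the quinone methide, or the freed enol may fail to close the lactone under the Lewis-acid conditions. The fallback separates the two events; it sets out from 13 and comes back at 15. Aqueous acid (2 M HCl, THF, 50 °C) should hydrolyse only the vinylogous methyl ester at C6 and close the lactone to 5-hydroxy-3,4-bis(4-methoxyphenyl)-7-phenyl-1-benzofuran-2,6-dione F7. The two anisole ethers of this robust lactone are then cleaved in molten pyridinium chloride at 190 °C.

**Further compounds**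

F1 | step 6 | 4-hydroxy-3-methoxy-4-[1-(4-methoxyphenyl)ethenyl]-2-phenylcyclobut-2-en-1-one (racemic) | C=C(c1ccc(OC)cc1)C1(O)C(OC)=C(c2ccccc2)C1=O
F2 | step 6 | 3-methoxy-5-(4-methoxyphenyl)-2-phenylbenzene-1,4-diol | COc1c(O)c(-c2ccc(OC)cc2)cc(O)c1-c1ccccc1
F3 | step 6 | 2-methoxy-6-(4-methoxyphenyl)-3-phenylcyclohexa-2,5-diene-1,4-dione | COC1=C(c2ccccc2)C(=O)C=C(c2ccc(OC)cc2)C1=O
F4 | step 6 | {[1-methoxy-2-(4-methoxyphenyl)ethenyl]oxy}trimethylsilane (E/Z mixture) | COC(O[Si](C)(C)C)=Cc1ccc(OC)cc1
F5 | step 6 | 5-hydroxy-6-methoxy-3,4-bis(4-methoxyphenyl)-7-phenyl-1-benzofuran-2(3H)-one (racemic) | COc1c(O)c(-c2ccc(OC)cc2)c2C(c3ccc(OC)cc3)C(=O)Oc2c1-c1ccccc1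
F6 | step 6 | 5,6-dihydroxy-3,4-bis(4-hydroxyphenyl)-7-phenyl-1-benzofuran-2(3H)-one (racemic) | Oc1ccc(cc1)C1C(=O)Oc2c1c(-c1ccc(O)cc1)c(O)c(O)c2-c1ccccc1
F0 | step 5 | none | none
F7 | step 7 | 5-hydroxy-3,4-bis(4-methoxyphenyl)-7-phenyl-1-benzofuran-2,6-dione | O=C1OC2=C(c3ccccc3)C(=O)C(O)=C(c3ccc(OC)cc3)C2=C1c1ccc(OC)cc1
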